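**Retrosynthetic overview**

- Feature: each benzene ring carries C4–OH para to the benzylic carbon C1, a second oxygen on C5, and bromine on C2, C3 and C6. In a perbrominated 4-hydroxyphenyl ring C3 and C5 are equivalent, so exchanging one ortho bromine for oxygen per ring gives the target pattern.
- The target comes from the bis(o-quinone) (C4=O and C5=O on each ring) by quinone-to-catechol reduction.
- The bis(o-quinone) comes from 1,2-bis(2,3,5,6-tetrabromo-4-hydroxyphenyl)ethane by two-directional IBX oxygenation: two C5–O bonds are made and two C5–Br bonds are lost.
- The octabromide comes from 4,4'-(ethane-1,2-diyl)diphenol by eightfold ring bromination; the whole carbon skeleton, including the CH2–CH2 bridge, is bought.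
- Ring order: no ring is formed; both benzene rings come intact from the bisphenol.

Key step: step 2

Remark: the target has no stereocentre and is achiral, so the requirement of a single enantiomer places no demand on the route.

**Route**

Step 1
Reactants: 1 4,4'-(ethane-1,2-diyl)diphenol; 2 bromine
Product: 4 1,2-bis(2,3,5,6-tetrabromo-4-hydroxyphenyl)ethane, via 1,2-bis(3,5-dibromo-4-hydroxyphenyl)ethane 3 (not isolated)
Conditions: Br2 (neat, large excess), AlBr3 (20 mol %), dark, 0 → 55 °C; excess Br2 distilled off, solid washed with water and recrystallised
Reagents that add atoms: bromine, BrBr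
Why: Electrophilic aromatic bromination: the four positions ortho to the OH groups react at once to give 3, and AlBr3-activated bromine then fills the four positions ortho to the CH2 groups, as in the exhaustive ring bromination of phenol and of 1,2-diphenylethane in neat bromine, with no regiochemical question because every ring C–H is replaced and the bridge is left alone under ionic, dark conditions.

Step 2
Reactants: 4 1,2-bis(2,3,5,6-tetrabromo-4-hydroxyphenyl)ethane; 5 2-iodoxybenzoic acid (IBX)
Product: 8 4,4'-(ethane-1,2-diyl)bis(3,5,6-tribromocyclohexa-3,5-diene-1,2-dione), via bis(aryloxy-λ5-iodane) 6 (not isolated), via bis(6-bromo-6-iodanyloxycyclohexa-2,4-dienone) 7 (not isolated)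
Conditions: IBX (6 equiv), DMF, dark, 23–40 °C; poured into water, extracted into EtOAc, crude used at once
Reagents that add atoms: 2-iodoxybenzoic acid, O=C1OI(=O)(O)c2ccccc12
Why: Proposed new method: each acidic tetrabromophenol should exchange with the hydroxy ligand of IBX to give the O-bound aryloxy-λ5-iodane 6, and the iodine(V) oxo ligand is then delivered intramolecularly (a [2,3]-type shift) to the ortho carbon C5, forming the C5–O bond and giving the 6-bromo-6-iodanyloxy dienone 7 with iodine at the I(III) level. Because C5 carries bromine and no hydrogen, 7 cannot tautomerise to a catechol; its gem-bromo-alkoxy carbon should instead ionise, bromide leaving with oxygen lone-pair assistance as the O–I(III) bond breaks, so that the second carbonyl of o-quinone 8 forms beside 2-iodosobenzoic acid and HBr. The closest known reaction type is the IBX ortho-oxidation of phenols to o-quinones, including its ipso variant at a methoxy-bearing ortho carbon that expels methanol; the oxidative para-dehalogenation of 2,4,6-trihalophenols to p-quinones shows that halide can leave from such dienones. No ring is closed and no stereocentre remains, since the two sp3 carbons of 7 are transient. The step needs ortho attack in preference to para or benzylic attack, and one oxygenation per ring: the para carbon is blocked by CH2, the two ortho carbons are equivalent, benzylic oxidation by IBX needs much higher temperature, and the electron-poor o-quinone has no phenol left to bind iodine again. The surplus of IBX allows for oxidant consumed by the bromide that is released.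

Step 3
Reactants: 8 4,4'-(ethane-1,2-diyl)bis(3,5,6-tribromocyclohexa-3,5-diene-1,2-dione)
Product: 9 4,4'-(ethane-1,2-diyl)bis(3,5,6-tribromobenzene-1,2-diol), i.e. 1,2-bis(2,3,6-tribromo-4,5-dihydroxyphenyl)ethane
Conditions: Na2S2O4 (excess), EtOAc/H2O, rt, under N2
Reagents that add atoms: none
Why: Quinone reduction: dithionite is a two-electron reductant that should convert each o-quinone into its catechol within minutes, as in the usual reductive work-up of IBX-derived o-quinones, while the aryl C–Br bonds and the saturated bridge are inert to it.

**Compound list**

1 | 4,4'-(ethane-1,2-diyl)diphenol | Oc1ccc(CCc2ccc(O)cc2)cc1 | starting material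
2 | bromine | BrBr | starting material
3 | 1,2-bis(3,5-dibromo-4-hydroxyphenyl)ethane | Oc1c(Br)cc(CCc2cc(Br)c(O)c(Br)c2)cc1Br | intermediate
4 | 1,2-bis(2,3,5,6-tetrabromo-4-hydroxyphenyl)ethane | Oc1c(Br)c(Br)c(CCc2c(Br)c(Br)c(O)c(Br)c2Br)c(Br)c1Br | intermediate
5 | 2-iodoxybenzoic acid (IBX) | O=C1OI(=O)(O)c2ccccc12 | starting material
6 | bis(aryloxy-λ5-iodane): 4 with each phenol oxygen bound to the iodine(V) of an IBX unit in place of its OH ligand (drawn with both rings at the same stage) | O=C1OI(=O)(Oc3c(Br)c(Br)c(CCc4c(Br)c(Br)c(OI5(=O)OC(=O)c6ccccc56)c(Br)c4Br)c(Br)c3Br)c2ccccc12 | intermediate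
7 | bis(6-bromo-6-iodanyloxycyclohexa-2,4-dienone): each ring a 2,4-dienone with C4=O and an sp3 C5 bearing Br and a 3-oxo-1,2-benziodoxol-1(3H)-yloxy group (two transient sp3 centres, configuration unassigned; drawn with both rings at the same stage) | O=C1C(Br)(OI2OC(=O)c3ccccc23)C(Br)=C(CCC4=C(Br)C(Br)(OI5OC(=O)c6ccccc56)C(=O)C(Br)=C4Br)C(Br)=C1Br | intermediate
8 | 4,4'-(ethane-1,2-diyl)bis(3,5,6-tribromocyclohexa-3,5-diene-1,2-dione) | O=C1C(=O)C(Br)=C(CCC2=C(Br)C(=O)C(=O)C(Br)=C2Br)C(Br)=C1Br | intermediate
9 | 4,4'-(ethane-1,2-diyl)bis(3,5,6-tribromobenzene-1,2-diol) (achiral) | Oc1c(O)c(Br)c(CCc2c(Br)c(O)c(O)c(Br)c2Br)c(Br)c1Br | target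

**Step count**

Total steps: 3. Longest linear sequence: 3.

**Steps most likely to fail**

1. Step 2 (proposed new method). The electron-poor, hindered tetrabromophenol may not accept the oxo ligand at a bromine-bearing carbon, so that the O-bound iodane only reverts. Alternatively, the bromide set free may be oxidised by iodine(III)/(V) to electrophilic bromine, which attacks the CH2-bearing para carbon and, after loss of HBr, degrades the bridge through a quinone methide. The fallback uses known chemistry, sets out from compound 1 and returns at compound 9. Compound 1 would be treated with IBX in DMF at rt, the established ortho-oxidation of 4-alkylphenols, to give 4,4'-(ethane-1,2-diyl)bis(cyclohexa-3,5-diene-1,2-dione) F1. This is reduced in the same flask with aqueous Na2S2O4 to 4,4'-(ethane-1,2-diyl)bis(benzene-1,2-diol) F2. Exhaustive bromination of F2 with Br2 (slightly more than 6 equiv) in AcOH at rt, followed by a dithionite wash to return any over-oxidised material, should brominate the three free positions of each catechol ring, all ortho or para to an OH, and give 9. Oxygen is thus installed before bromine and no bromine-for-oxygen exchange is needed.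

2. Step 1. Bromination may stop before the hindered positions next to the CH2 groups are filled. The free phenol may also be oxidised by bromine (para-ipso bromination, then loss of HBr to a quinone methide), which would lead to bromination or dehydrogenation of the ethylene bridge. The fallback sets out from compound 1 and returns at compound 4. Compound 1 would be O-methylated (MeI, K2CO3, acetone) to 1,2-bis(4-methoxyphenyl)ethane F3, in which the quinone methide path is closed. Exhaustive bromination (neat Br2, Fe powder cat., dark) should give 1,2-bis(2,3,5,6-tetrabromo-4-methoxyphenyl)ethane F4. Cleavage of both methyl ethers with BBr3 in CH2Cl2 (0 °C → rt, then water) gives 4; any ether cleavage during the bromination leads to 4 as well.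

3. Step 3. Sulfite or bisulfite may add to the strongly electrophilic bromo-o-quinone and displace a vinylic bromide. The quinone may be hydrated during aqueous handling, or the catechol may be reoxidised by air on isolation. The fallback sets out from compound 8 and returns at compound 9. Reductive acetylation of 8 (Zn dust, Ac2O, NaOAc, rt) should give the air-stable, purifiable 4,4'-(ethane-1,2-diyl)bis(3,5,6-tribromo-1,2-phenylene) tetraacetate F5. Acid-catalysed methanolysis of F5 (HCl in MeOH, 50 °C) releases 9 without exposing a catecholate to air.

Further compounds
F1 | step 2 | 4,4'-(ethane-1,2-diyl)bis(cyclohexa-3,5-diene-1,2-dione) | O=C1C(=O)C=C(CCC2=CC(=O)C(=O)C=C2)C=C1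
F2 | step 2 | 4,4'-(ethane-1,2-diyl)bis(benzene-1,2-diol) | Oc1ccc(CCc2ccc(O)c(O)c2)cc1O
F3 | step 1 | 1,2-bis(4-methoxyphenyl)ethane | COc1ccc(CCc2ccc(OC)cc2)cc1
F4 | step 1 | 1,2-bis(2,3,5,6-tetrabromo-4-methoxyphenyl)ethane | COc1c(Br)c(Br)c(CCc2c(Br)c(Br)c(OC)c(Br)c2Br)c(Br)c1Br
F5 | step 3 | 4,4'-(ethane-1,2-diyl)bis(3,5,6-tribromo-1,2-phenylene) tetraacetate | CC(=O)Oc1c(OC(C)=O)c(Br)c(CCc2c(Br)c(OC(C)=O)c(OC(C)=O)c(Br)c2Br)c(Br)c1Br
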